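A small charge of Xc, 2.10 mM in the amber run against 6.40 mM in the violet run, was the case I had to price.

| flask | Xa | Xb | Xc | time |
|---|---|---|---|---|
| violet | 80.0 mM | 240 mM | 6.40 mM |  |
| green | 32.0 mM | 192 mM | 6.40 mM |  |
| grey | 80.0 mM | 240 mM | 9.60 mM |  |
| amber | 80.0 mM | 120 mM | 2.10 mM | 28 h |

- violet run (time / h: [Xp] / mM): 1.2: 26.0; 3.8: 36.4; 7.2: 41.6; 11: 43.4; 16: 46.4; 22: 52.1; 28: 54.7
- green run (time / h: [Xp] / mM): 1.2: 11.0; 3.8: 14.5; 7.2: 15.8; 11: 16.5; 16: 18.4; 22: 19.9; 28: 21.4
- grey run (time / h: [Xp] / mM): 1.2: 35.4; 3.8: 47.6; 7.2: 50.6; 11: 52.5; 16: 54.8; 22: 58.2; 28: 61.3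

(readings scatter by 0.6 mM)

- Overall: Xa + Xb -> Xp, with Xc as catalyst.
- Constant volume, constant temperature.
- Bound and free are read together.
- "The second partner" is Xb.
- An order is taken over about fifteen percent of the charge, up and down.

- how the opening rate goes with [Xc] round the charge of the violet run: the exponent of the rate at two percent of Xa gone to Xp
- the green run starts with 48.0 mM less of Xa and of Xb than the violet run, and with no Xp. Compared where both hold the same amount of Xa, once fifteen percent of what the green run was charged with has turned into Xp, is the green run faster, slower or alike (within a tenth)?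
- Xp in the amber run at 28 h, as a share of the Xa charged

I began with a zero for the scale. The green run starts 48.0 mM short in Xa and in Xb alike, so at the point asked for it holds the same [Xa] and [Xb] as the violet run, with the same Xc charged. A lasting catalyst, with Xp taking no part in the rate, puts the rate ratio there at 1. The readings gave 9.17 mM h⁻¹ on average over the first 1.2 h of the green run, which spans that point, and 0.433 mM h⁻¹ in the violet run between 22 h and 28 h, where it crosses that [Xa]. The green run was faster, by a ratio of about 21.2, so I read the activity as having faded with age.

Each run therefore makes a burst and then creeps. At 11 h the violet and green runs had turned 54.2% and 51.6% of their Xa, so I treated Xa as pseudo-first-order and counted in the exponent ln([Xa] charged/[Xa] left).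

The violet tail from 11 h to 28 h ran at 0.0217 h⁻¹. I took this as a background step first order in Xa and in Xb, which gives 0.114 M⁻¹ h⁻¹. That is my assumption: the mean [Xb] of the tails, 0.191 M in the violet run and 0.173 M in the green, lie too close to test it.

Taking the tail's share from the violet exponent at 11 h and dividing by the Xc charged left 84.9 M⁻¹. I call this the burst allowance, the exponent a charge delivers per unit of [Xc] charged before it fades. Using it in proportion to [Xc] presumes an order near one, and the exponents of the grey and violet runs at 1.2 h gave a reading of 0.978.

For the amber run the allowance gives an exponent of 0.178, or 0.0131 M of Xp. A first pass with [Xb] at 0.107 M gave 0.0324 M of Xp at 28 h, so I put the mean [Xb] of the amber tail at about 0.0973 M. My figure was 38.6%.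

The forecast gave 1.05 (0.8 to 1.35), faster, and 47% (34% to 57%) for the amber run, “trimmed for possible Xb dependence of the tail”, which stood above my figure.

The simulation gave an order of 0.97, the green run faster at a ratio of 20, and 37.9% for the amber run.

    Xc + Xa → Xc.Xa (84.60 M⁻¹ h⁻¹)
    Xc.Xa + Xb → Xp + Xc (489.6 M⁻¹ h⁻¹)
    Xc → G (0.9792 h⁻¹)
    Xa + Xb → Xp (0.1076 M⁻¹ h⁻¹)

That amber share is an exponent of 0.477, of which my allowance accounts for 0.178, leaving 0.299 for the background. Taking out the step from Xc to G moves the readings by 39 in units of the scatter, root mean square. In the grey run the allowance gives 0.815, above the ln(2) of 0.693, while in the violet run it gives 0.543, below it. The Xp made came to half of the Xa charged at 1.67 h in the grey run and at 6.33 h in the violet run.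

The runs are simulated for substances that don't exist, and the scatter is random.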